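**Plan**

- Retrosynthesis: after the methyl and tosyl groups, the quinone and the C4 ketone are taken back, the trione ring is cut at C4–C4a and C1–C8a, giving an aryne and a 3-aminocyclobutenone that holds C1–C4. The cyclobutenone is cut into an aryloxy(ethyl)ketene and ethoxyacetylene, the C2–O ether into a 2-naphthol and a 2-bromobutanoate, and the oxygenated ring of the naphthol into an aryllithium and a squarate-derived cyclobutenedione.
- Forward order: ring A of the naphthol (thermal cyclobutenone ring expansion), the ether link, the four-membered ring by ketene/ynol ether [2+2], then the trione ring by aryne insertion; the C4 ketone, the quinone and the free phenols come last.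
- Enabling feature: in the trione half (C1 = ketone on C8a, C2 = quaternary carbon, C3/C4 = the 1,2-diketone) the adjacent arene carbons C4a and C8a hold both ends of the chain C4–C3–C2–C1 and lie between the oxygens on C5 and C8. C4a/C8a can therefore be an aryne steered by its two flanking oxygens, and the chain a strained C1=C4 enaminone.
- Stereochemistry: the only stereocentre, quaternary C2, comes from separating the two diastereomeric enaminones that the achiral cyclobutane-1,3-dione forms with (S)-2-(methoxymethyl)pyrrolidine. It has no α-hydrogen and is carried unchanged; only its descriptor changes with the CIP priorities.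

Key step: step 16

Abbreviations: ArO = (3-ethyl-1,4,5,7,8-pentamethoxynaphthalen-2-yl)oxy; Ts = 4-methylbenzenesulfonyl; ring A of the naphthalene is the ring carrying the ethyl group, ring B the other.

Remark: the 5,8-dihydroxy-1,4-naphthoquinone half of the target is one of two rapidly interconverting naphthazarin tautomers; the route aims at this compound whichever tautomer prevails.

**Route**

Step 1
Reactants: 1 2-hydroxy-4,5-dimethoxybenzaldehyde
Product: 2 2-formyl-4,5-dimethoxyphenyl 4-methylbenzenesulfonate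
Conditions: TsCl, Et3N, DMAP (cat.), CH2Cl2, 0 °C to rt
Reagents that add atoms: 4-methylbenzenesulfonyl chloride, Cc1ccc(cc1)S(Cl)(=O)=O
Why: O-sulfonylation of a phenol; the tosylate later masks the C8 oxygen and steers the aryne.

Step 2
Reactants: 2 2-formyl-4,5-dimethoxyphenyl 4-methylbenzenesulfonate
Product: 4 2-hydroxy-4,5-dimethoxyphenyl 4-methylbenzenesulfonate, via aryl formate 3 (not isolated)
Conditions: mCPBA, CH2Cl2, rt; then K2CO3 (cat.), MeOH, 0 °C
Reagents that add atoms: 3-chloroperbenzoic acid, OOC(=O)c1cccc(Cl)c1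
Why: Baeyer–Villiger oxidation in which the para-methoxy aryl group migrates in preference to hydrogen, followed by methanolysis of the formate under conditions that spare the sulfonate (an O-to-O tosyl shift would be degenerate because the parent catechol is symmetric).

Step 3
Reactants: 4 2-hydroxy-4,5-dimethoxyphenyl 4-methylbenzenesulfonate
Product: 5 3-bromo-2-hydroxy-4,5-dimethoxyphenyl 4-methylbenzenesulfonate
Conditions: NBS, CH2Cl2, −20 to 0 °C
Reagents that add atoms: N-bromosuccinimide, BrN1C(=O)CCC1=O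
Why: electrophilic aromatic bromination at the only free position ortho to the phenol, which the neighbouring methoxy group activates as well.

Step 4
Reactants: 5 3-bromo-2-hydroxy-4,5-dimethoxyphenyl 4-methylbenzenesulfonate
Product: 8 3,4-dimethoxy-6-(tosyloxy)-2-(trimethylsilyl)phenyl trifluoromethanesulfonate, via silyl ether 6 (not isolated), via lithium phenoxide 7 (not isolated)
Conditions: (Me3Si)2NH, THF, 65 °C, then evaporation; n-BuLi (1.0 equiv), THF, −100 to −78 °C; Tf2O, −78 °C to rt
Reagents that add atoms: hexamethyldisilazane, C[Si](C)(C)N[Si](C)(C)C; trifluoromethanesulfonic anhydride, FC(F)(F)S(=O)(=O)OS(=O)(=O)C(F)(F)F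
Why: O-silylation, bromine–lithium exchange and retro-Brook shift of silicon from oxygen to carbon, then O-triflation, the standard entry to 2-silylaryl triflates; at this temperature the exchange should be faster than attack of the alkyllithium at the sulfonate.

Step 5
Reactants: 9 3-bromo-4,5-dimethoxybenzaldehyde
Product: 11 3-bromo-4,5-dimethoxyphenol, via aryl formate 10 (not isolated)
Conditions: mCPBA, CH2Cl2, rt; then K2CO3 (cat.), MeOH, rt
Reagents that add atoms: 3-chloroperbenzoic acid, OOC(=O)c1cccc(Cl)c1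
Why: Baeyer–Villiger oxidation of an electron-rich benzaldehyde (aryl migration favoured by the para-methoxy group) and methanolysis of the formate.

Step 6
Reactants: 11 3-bromo-4,5-dimethoxyphenol
Product: 12 1-bromo-2,3,5-trimethoxybenzene
Conditions: MeI, K2CO3, acetone, reflux
Reagents that add atoms: iodomethane, CI
Why: Williamson O-methylation of a phenol.

Step 7
Reactants: 13 3,4-diisopropoxycyclobut-3-ene-1,2-dione (diisopropyl squarate)
Product: 15 3-ethyl-4-isopropoxycyclobut-3-ene-1,2-dione, via hydroxycyclobutenone 14 (not isolated)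
Conditions: EtMgBr, THF, −78 °C; aq. NH4Cl; then 12 M HCl (cat.), CH2Cl2, rt
Reagents that add atoms: ethylmagnesium bromide, CC[Mg]Br
Why: 1,2-addition of the Grignard reagent to the squarate and acid-promoted loss of isopropanol from the adduct, the usual route to 3-alkyl-4-alkoxycyclobutenediones.

Step 8
Reactants: 12 1-bromo-2,3,5-trimethoxybenzene; 15 3-ethyl-4-isopropoxycyclobut-3-ene-1,2-dione
Product: 17 2-ethyl-4-hydroxy-3-isopropoxy-4-(2,3,5-trimethoxyphenyl)cyclobut-2-en-1-one (racemic), via aryllithium 16 (not isolated)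
Conditions: n-BuLi, THF, −78 °C; then 15, −78 °C; aq. NH4Cl
Reagents that add atoms: none
Why: bromine–lithium exchange and 1,2-addition of the aryllithium to the ketone next to the alkoxy-bearing carbon, the other carbonyl being deactivated as a vinylogous ester.

Step 9
Reactants: 17 2-ethyl-4-hydroxy-3-isopropoxy-4-(2,3,5-trimethoxyphenyl)cyclobut-2-en-1-one
Product: 20 3-ethyl-2-isopropoxy-1,4,5,7,8-pentamethoxynaphthalene, via vinylketene 18 (not isolated), via naphthalene-1,4-diol 19 (not isolated)
Conditions: p-xylene, 138 °C, argon; then evaporation, Me2SO4, K2CO3, acetone, reflux, argon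
Reagents that add atoms: dimethyl sulfate, COS(=O)(=O)OC
Why: thermal 4π-electrocyclic ring opening to the vinylketene, 6π-electrocyclisation onto the only free ortho carbon of the aryl group and tautomerisation give the naphthalene-1,4-diol with ethyl and isopropoxy placed by the cyclobutenone, and both phenols are then methylated (Williamson) before air can oxidise them.

Step 10
Reactants: 20 3-ethyl-2-isopropoxy-1,4,5,7,8-pentamethoxynaphthalene
Product: 21 3-ethyl-1,4,5,7,8-pentamethoxynaphthalen-2-ol
Conditions: BCl3, CH2Cl2, −78 to 0 °C; then H2O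
Reagents that add atoms: none
Why: Lewis-acid ether cleavage in which BCl3 removes the secondary isopropyl group much faster than methyl groups, the more so as this oxygen is the twisted one between two ortho substituents.

Step 11
Reactants: 21 3-ethyl-1,4,5,7,8-pentamethoxynaphthalen-2-ol; 22 ethyl 2-bromobutanoate (racemic)
Product: 23 ethyl 2-(ArO)butanoate (racemic)
Conditions: Cs2CO3, DMF, 60 °C
Reagents that add atoms: none
Why: Williamson ether synthesis (SN2 of the caesium naphthoxide on the α-bromo ester); the stereocentre is formed racemic and is erased in step 14.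

Step 12
Reactants: 23 ethyl 2-(ArO)butanoate
Product: 24 2-(ArO)butanoic acid (racemic)
Conditions: LiOH, THF/MeOH/H2O, rt; then 1 M HCl
Reagents that add atoms: lithium hydroxide, [Li+].[OH-]
Why: ester saponification.

Step 13
Reactants: 24 2-(ArO)butanoic acid; 25 ethoxyacetylene
Product: 28 3-ethoxy-4-ethyl-4-(ArO)cyclobut-2-en-1-one (racemic), via acid chloride 26 (not isolated), via aryloxy(ethyl)ketene 27 (not isolated)
Conditions: 1-chloro-N,N,2-trimethylprop-1-en-1-amine, CH2Cl2, 0 °C to rt; then 25 (3 equiv), Et3N, CH2Cl2, 0 °C to rt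
Reagents that add atoms: none
Why: neutral acid chloride formation, dehydrochlorination to the ketene and regioselective [2+2] cycloaddition with the ynol ether (ketene carbonyl carbon to the unsubstituted alkyne carbon), the standard entry to 4,4-disubstituted 3-ethoxycyclobutenones.

Step 14
Reactants: 28 3-ethoxy-4-ethyl-4-(ArO)cyclobut-2-en-1-one
Product: 29 2-ethyl-2-(ArO)cyclobutane-1,3-dione (achiral)
Conditions: 2 M HCl, THF, rt
Reagents that add atoms: water, O
Why: acid hydrolysis of the vinylogous ester; the two carbonyl groups of the dione are enantiotopic, so the racemic centre of 28 disappears.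

Step 15
Reactants: 29 2-ethyl-2-(ArO)cyclobutane-1,3-dione; 30 (S)-2-(methoxymethyl)pyrrolidine
Product: 31 (4S)-4-ethyl-4-(ArO)-3-[(2S)-2-(methoxymethyl)pyrrolidin-1-yl]cyclobut-2-en-1-one
Conditions: TsOH·H2O (cat.), toluene, 4 Å molecular sieves, 80 °C; chromatography on SiO2
Reagents that add atoms: none
Why: condensation of a cyclic 1,3-dione with a secondary amine to the vinylogous amide; attack at one or the other enantiotopic carbonyl gives 31 or its (4R) epimer, which are diastereomers and are separated (C4 to be assigned by X-ray analysis), and the unwanted epimer can be hydrolysed back to 29 with aqueous acid and recycled.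

Step 16
Reactants: 31 (4S)-4-ethyl-4-(ArO)-3-[(2S)-2-(methoxymethyl)pyrrolidin-1-yl]cyclobut-2-en-1-one; 8 3,4-dimethoxy-6-(tosyloxy)-2-(trimethylsilyl)phenyl trifluoromethanesulfonate
Product: 36 (R)-2-ethyl-2-(ArO)-5,6-dimethoxy-8-(tosyloxy)naphthalene-1,3(2H,4H)-dione, via aryne 32 (not isolated), via aryl anion iminium zwitterion 33 (not isolated), via fused benzocyclobutene 34 (not isolated), via iminium enolate 35 (not isolated)
Conditions: 8 (1.3 equiv), CsF (3 equiv), MeCN, rt to 40 °C; then 1 M HCl, THF, rt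
Reagents that add atoms: water, O
Why: Proposed new method: CsF removes the silyl group of 8 and triflate departs to give aryne 32; the nucleophilic carbon C4 of the push-pull enaminone 31 adds to C4a (zwitterion 33), the aryl anion at C8a closes on the neighbouring iminium carbon C1 to the benzocyclobutene-fused aminocyclobutanone 34, and its central C1–C4 bond, which lies between an amine donor and a ketone acceptor and carries the strain of two four-membered rings, breaks to the aromatic iminium enolate 35, which aqueous acid protonates at C4 and hydrolyses at C1 with release of the pyrrolidine. The closest known reaction types are the insertion of arynes into the C=C bond of cyclic vinylogous amides and the acyl-alkylation of arynes by β-dicarbonyl compounds; neither has been shown on a 3-aminocyclobutenone. The six-membered ring is closed indirectly: a 4-exo-trig closure of the aryl anion onto the iminium carbon (net [2+2] of the aryne with C1=C4) is followed by four-to-six ring expansion, so that C4–C4a and C1–C8a are made and C1–C4 is lost. No stereocentre is created; quaternary C2 is a spectator, and because the amine-bearing carbon becomes C1 the configuration of 31 is transferred only if the aryl anion picks the cationic iminium carbon and not the ketone C3 (which would lead to the enantiomer), a choice the positive charge should secure. The regioselectivity needed is attack at C4a: the tosyloxy group beside C8a is the stronger σ-acceptor and the bulkier neighbour, so the negative charge develops at C8a and the enaminone enters beside the methoxy group. Tosylate instead of triflate at C8 keeps the C8a anion from expelling sulfonate before it closes, and the tertiary amine leaves no N–H for N-arylation.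

Step 17
Reactants: 36 (R)-2-ethyl-2-(ArO)-5,6-dimethoxy-8-(tosyloxy)naphthalene-1,3(2H,4H)-dione
Product: 37 (R)-2-ethyl-8-hydroxy-5,6-dimethoxy-2-(ArO)naphthalene-1,3(2H,4H)-dione
Conditions: LiOH, THF/H2O (degassed), rt to 40 °C, argon; then aq. NH4Cl
Reagents that add atoms: none
Why: hydroxide cleaves the S–O bond of the aryl sulfonate, eased by the ortho-acyl phenoxide leaving group, while the dione rests as its C3–C4 enolate, which shields both carbonyls from retro-Claisen cleavage; C2 cannot epimerise.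

Step 18
Reactants: 37 (R)-2-ethyl-8-hydroxy-5,6-dimethoxy-2-(ArO)naphthalene-1,3(2H,4H)-dione
Product: 38 (S)-2-ethyl-8-hydroxy-5,6-dimethoxy-2-(ArO)naphthalene-1,3,4(2H)-trione
Conditions: SeO2, 1,4-dioxane/H2O, 90 °C
Reagents that add atoms: selenium dioxide, O=[Se]=O
Why: Riley oxidation of the C4 methylene, which is benzylic, α to the C3 ketone and the only enolisable position in the molecule.

Step 19
Reactants: 38 (S)-2-ethyl-8-hydroxy-5,6-dimethoxy-2-(ArO)naphthalene-1,3,4(2H)-trione
Product: 39 (S)-2-ethyl-2-[(3-ethyl-5,7,8-trimethoxy-1,4-dioxo-1,4-dihydronaphthalen-2-yl)oxy]-8-hydroxy-5,6-dimethoxynaphthalene-1,3,4(2H)-trione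
Conditions: (NH4)2Ce(NO3)6 (2.2 equiv), MeCN/H2O, 0 °C
Reagents that add atoms: water, O
Why: oxidative demethylation of a 1,4-dimethoxyarene by tetravalent cerium, the electron-rich naphthalene being oxidised well below the potential of the doubly acylated, hydrogen-bonded phenol ring; should ring B be oxidised instead of ring A, the isomeric quinone converges on the same naphthazarin in step 20.

Step 20
Reactants: 39 (S)-2-ethyl-2-[(3-ethyl-5,7,8-trimethoxy-1,4-dioxo-1,4-dihydronaphthalen-2-yl)oxy]-8-hydroxy-5,6-dimethoxynaphthalene-1,3,4(2H)-trione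
Product: 40 (S)-2-ethyl-2-[(3-ethyl-5,7,8-trihydroxy-1,4-dioxo-1,4-dihydronaphthalen-2-yl)oxy]-5,6,8-trihydroxynaphthalene-1,3,4(2H)-trione (CNP0325426.1)
Conditions: BBr3 (excess), CH2Cl2, −78 to 0 °C; then H2O
Reagents that add atoms: none
Why: Lewis-acid cleavage of the five aryl methyl ethers by BBr3 (bromide attacks the methyl groups); the ether between the halves has a quaternary alkyl carbon flanked by two carbonyl groups and offers no such pathway.

**Compound list**

1 | 2-hydroxy-4,5-dimethoxybenzaldehyde | COc1cc(O)c(C=O)cc1OC | starting material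
2 | 2-formyl-4,5-dimethoxyphenyl 4-methylbenzenesulfonate | COc1cc(OS(=O)(=O)c2ccc(C)cc2)c(C=O)cc1OC | intermediate
3 | 2-(formyloxy)-4,5-dimethoxyphenyl 4-methylbenzenesulfonate (not isolated) | COc1cc(OS(=O)(=O)c2ccc(C)cc2)c(OC=O)cc1OC | intermediate
4 | 2-hydroxy-4,5-dimethoxyphenyl 4-methylbenzenesulfonate | COc1cc(OS(=O)(=O)c2ccc(C)cc2)c(O)cc1OC | intermediate
5 | 3-bromo-2-hydroxy-4,5-dimethoxyphenyl 4-methylbenzenesulfonate | COc1c(OC)cc(OS(=O)(=O)c2ccc(C)cc2)c(O)c1Br | intermediate
6 | 3-bromo-4,5-dimethoxy-2-(trimethylsilyloxy)phenyl 4-methylbenzenesulfonate (not isolated) | COc1c(OC)cc(OS(=O)(=O)c2ccc(C)cc2)c(O[Si](C)(C)C)c1Br | intermediate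
7 | lithium 3,4-dimethoxy-6-(tosyloxy)-2-(trimethylsilyl)phenoxide (not isolated) | COc1c(OC)cc(OS(=O)(=O)c2ccc(C)cc2)c([O-])c1[Si](C)(C)C.[Li+] | intermediate
8 | 3,4-dimethoxy-6-(tosyloxy)-2-(trimethylsilyl)phenyl trifluoromethanesulfonate | C[Si](C)(C)c1c(OC)c(OC)cc(OS(=O)(=O)c2ccc(C)cc2)c1OS(=O)(=O)C(F)(F)F | intermediate
9 | 3-bromo-4,5-dimethoxybenzaldehyde | COc1cc(C=O)cc(Br)c1OC | starting material
10 | 3-bromo-4,5-dimethoxyphenyl formate (not isolated) | COc1cc(OC=O)cc(Br)c1OC | intermediate
11 | 3-bromo-4,5-dimethoxyphenol | COc1cc(O)cc(Br)c1OC | intermediate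
12 | 1-bromo-2,3,5-trimethoxybenzene | COc1cc(Br)c(OC)c(OC)c1 | intermediate
13 | 3,4-diisopropoxycyclobut-3-ene-1,2-dione | CC(C)OC1=C(OC(C)C)C(=O)C1=O | starting material
14 | 4-ethyl-4-hydroxy-2,3-diisopropoxycyclobut-2-en-1-one, racemic, present as its magnesium alkoxide (not isolated) | CCC1(O)C(OC(C)C)=C(OC(C)C)C1=O | intermediate
15 | 3-ethyl-4-isopropoxycyclobut-3-ene-1,2-dione | CCC1=C(OC(C)C)C(=O)C1=O | intermediate
16 | (2,3,5-trimethoxyphenyl)lithium (not isolated) | [Li]c1cc(OC)cc(OC)c1OC | intermediate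
17 | 2-ethyl-4-hydroxy-3-isopropoxy-4-(2,3,5-trimethoxyphenyl)cyclobut-2-en-1-one, racemic | CCC1=C(OC(C)C)C(O)(c2cc(OC)cc(OC)c2OC)C1=O | intermediate
18 | 2-ethyl-4-hydroxy-3-isopropoxy-4-(2,3,5-trimethoxyphenyl)buta-1,3-dien-1-one, vinylketene (not isolated) | CCC(=C=O)C(OC(C)C)=C(O)c1cc(OC)cc(OC)c1OC | intermediate
19 | 3-ethyl-2-isopropoxy-5,7,8-trimethoxynaphthalene-1,4-diol (not isolated) | CCc1c(O)c2c(OC)cc(OC)c(OC)c2c(O)c1OC(C)C | intermediate
20 | 3-ethyl-2-isopropoxy-1,4,5,7,8-pentamethoxynaphthalene | CCc1c(OC)c2c(OC)cc(OC)c(OC)c2c(OC)c1OC(C)C | intermediate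
21 | 3-ethyl-1,4,5,7,8-pentamethoxynaphthalen-2-ol | CCc1c(OC)c2c(OC)cc(OC)c(OC)c2c(OC)c1O | intermediate
22 | ethyl 2-bromobutanoate, racemic | CCC(Br)C(=O)OCC | starting material
23 | ethyl 2-[(3-ethyl-1,4,5,7,8-pentamethoxynaphthalen-2-yl)oxy]butanoate, racemic | CCOC(=O)C(CC)Oc1c(CC)c(OC)c2c(OC)cc(OC)c(OC)c2c1OC | intermediate
24 | 2-[(3-ethyl-1,4,5,7,8-pentamethoxynaphthalen-2-yl)oxy]butanoic acid, racemic | CCC(Oc1c(CC)c(OC)c2c(OC)cc(OC)c(OC)c2c1OC)C(O)=O | intermediate
25 | ethoxyacetylene | CCOC#C | starting material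
26 | 2-(ArO)butanoyl chloride (not isolated) | CCC(Oc1c(CC)c(OC)c2c(OC)cc(OC)c(OC)c2c1OC)C(Cl)=O | intermediate
27 | 2-(ArO)but-1-en-1-one, aryloxy(ethyl)ketene (not isolated) | CCC(=C=O)Oc1c(CC)c(OC)c2c(OC)cc(OC)c(OC)c2c1OC | intermediate
28 | 3-ethoxy-4-ethyl-4-(ArO)cyclobut-2-en-1-one, racemic | CCOC1=CC(=O)C1(CC)Oc2c(CC)c(OC)c3c(OC)cc(OC)c(OC)c3c2OC | intermediate
29 | 2-ethyl-2-(ArO)cyclobutane-1,3-dione, achiral | CCC1(Oc2c(CC)c(OC)c3c(OC)cc(OC)c(OC)c3c2OC)C(=O)CC1=O | intermediate
30 | (S)-2-(methoxymethyl)pyrrolidine | COC[C@@H]1CCCN1 | starting material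
31 | (4S)-4-ethyl-4-(ArO)-3-[(2S)-2-(methoxymethyl)pyrrolidin-1-yl]cyclobut-2-en-1-one | COC[C@@H]1CCCN1C2=CC(=O)[C@@]2(CC)Oc3c(CC)c(OC)c4c(OC)cc(OC)c(OC)c4c3OC | intermediate
32 | 3,4-dimethoxy-6-(tosyloxy)benzyne (not isolated) | COC1=C(OC)C=C(OS(=O)(=O)c2ccc(C)cc2)C#C1 | intermediate
33 | zwitterion: cyclobutanone bearing the C1 pyrrolidinium ylidene and, on C4, the 2,3-dimethoxy-5-(tosyloxy)phenyl group with its anion at C8a; C2 (S), pyrrolidine (S), C4 undefined (not isolated) | COC[C@@H]1CCC[N+]1=C2C(c3c(OC)c(OC)cc(OS(=O)(=O)c4ccc(C)cc4)[c-]3)C(=O)[C@@]2(CC)Oc5c(CC)c(OC)c6c(OC)cc(OC)c(OC)c6c5OC | intermediate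
34 | benzocyclobutene-fused aminocyclobutanone: C1 (pyrrolidinyl) bonded to C8a, C2 and C4, C4 bonded to C4a and C3; ring fusion C1/C4 cis, otherwise undefined (not isolated) | COC[C@@H]1CCCN1C23c4c(OS(=O)(=O)c5ccc(C)cc5)cc(OC)c(OC)c4C2C(=O)[C@@]3(CC)Oc6c(CC)c(OC)c7c(OC)cc(OC)c(OC)c7c6OC | intermediate
35 | ring-expanded iminium enolate: C1 pyrrolidinium ylidene on C8a, C3 enolate conjugated with C4 (not isolated) | COC[C@@H]1CCC[N+]1=C2c3c(OS(=O)(=O)c4ccc(C)cc4)cc(OC)c(OC)c3C=C([O-])[C@@]2(CC)Oc5c(CC)c(OC)c6c(OC)cc(OC)c(OC)c6c5OC | intermediate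
36 | (R)-2-ethyl-2-(ArO)-5,6-dimethoxy-8-(tosyloxy)naphthalene-1,3(2H,4H)-dione | CCc1c(O[C@]2(CC)C(=O)Cc3c(OC)c(OC)cc(OS(=O)(=O)c4ccc(C)cc4)c3C2=O)c(OC)c2c(OC)c(OC)cc(OC)c2c1OC | intermediate
37 | (R)-2-ethyl-8-hydroxy-5,6-dimethoxy-2-(ArO)naphthalene-1,3(2H,4H)-dione | CCc1c(O[C@]2(CC)C(=O)Cc3c(OC)c(OC)cc(O)c3C2=O)c(OC)c2c(OC)c(OC)cc(OC)c2c1OC | intermediate
38 | (S)-2-ethyl-8-hydroxy-5,6-dimethoxy-2-(ArO)naphthalene-1,3,4(2H)-trione | CCc1c(O[C@]2(CC)C(=O)C(=O)c3c(OC)c(OC)cc(O)c3C2=O)c(OC)c2c(OC)c(OC)cc(OC)c2c1OC | intermediate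
39 | (S)-2-ethyl-2-[(3-ethyl-5,7,8-trimethoxy-1,4-dioxo-1,4-dihydronaphthalen-2-yl)oxy]-8-hydroxy-5,6-dimethoxynaphthalene-1,3,4(2H)-trione | CCC1=C(O[C@]2(CC)C(=O)C(=O)c3c(OC)c(OC)cc(O)c3C2=O)C(=O)c2c(OC)c(OC)cc(OC)c2C1=O | intermediate
40 | (S)-2-ethyl-2-[(3-ethyl-5,7,8-trihydroxy-1,4-dioxo-1,4-dihydronaphthalen-2-yl)oxy]-5,6,8-trihydroxynaphthalene-1,3,4(2H)-trione | CCC1=C(O[C@]2(CC)C(=O)C(=O)c3c(O)c(O)cc(O)c3C2=O)C(=O)c2c(O)c(O)cc(O)c2C1=O | target

**Step count and risks**

Total: 20 steps. Longest linear sequence: 15 steps (steps 5, 6 and 8 to 20, from 9).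

Steps most likely to fail:

1. Step 16. After the first C–C bond forms, the zwitterion may pass a proton from C4 to the aryl anion (plain C-arylation without ring expansion), the aryne may be attacked at the wrong carbon, or the product enolate may take up a second aryne. The fallback builds the same ring in two known stages and sets out from acid 24 and triflate 8.
   - Acid 24 is activated with 1,1'-carbonyldiimidazole and acylates potassium methyl malonate (MgCl2, Et3N, THF) to give methyl 4-(ArO)-3-oxohexanoate F1.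
   - F1 undergoes the established aryne acyl-alkylation with 8 (CsF, MeCN, 80 °C) to give methyl 2-[2-(2-(ArO)butanoyl)-5,6-dimethoxy-3-(tosyloxy)phenyl]acetate F2.
   - NaH in THF closes the ring by Dieckmann condensation to racemic 2-ethyl-2-(ArO)-5,6-dimethoxy-8-(tosyloxy)naphthalene-1,3(2H,4H)-dione F3.
   - Preparative chromatography on a chiral stationary phase should deliver the (R) enantiomer, which is 36, where the route is rejoined.

2. Step 15. The hindered amine may stop at the ammonium enolate salt, or open the strained diketone by retro-Claisen attack before it condenses beside the fully substituted carbon. The fallback sets out from dione 29: oxalyl chloride (CH2Cl2, 0 °C) converts it into the vinylogous acid chloride 3-chloro-4-ethyl-4-(ArO)cyclobut-2-en-1-one F4 (racemic). Addition–elimination with 30 and Et3N in CH2Cl2 then gives 31 together with its C4 epimer (4R)-4-ethyl-4-(ArO)-3-[(2S)-2-(methoxymethyl)pyrrolidin-1-yl]cyclobut-2-en-1-one F5, which are separated on SiO2; the route is rejoined at 31.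

3. Step 19. The oxidant may go on to oxidise the free para-methoxyphenol of the trione half, or degrade the electron-rich ring before both methoxy groups are lost. The fallback reverses the order and sets out from 38: BBr3 (CH2Cl2, −78 to 0 °C) removes all seven methyl groups to give the leuco compound (S)-2-ethyl-2-[(3-ethyl-1,4,5,7,8-pentahydroxynaphthalen-2-yl)oxy]-5,6,8-trihydroxynaphthalene-1,3,4(2H)-trione F6. Its electron-rich tetrahydroxylated ring should be oxidised by air (EtOAc/pH 7 buffer) to the naphthazarin, so the route is rejoined at target 40 without a cerium oxidant.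

Further compounds
F1 | step 16 | methyl 4-[(3-ethyl-1,4,5,7,8-pentamethoxynaphthalen-2-yl)oxy]-3-oxohexanoate, racemic | CCC(Oc1c(CC)c(OC)c2c(OC)cc(OC)c(OC)c2c1OC)C(=O)CC(=O)OC
F2 | step 16 | methyl 2-[2-(2-(ArO)butanoyl)-5,6-dimethoxy-3-(tosyloxy)phenyl]acetate, racemic | CCC(Oc1c(CC)c(OC)c2c(OC)cc(OC)c(OC)c2c1OC)C(=O)c1c(OS(=O)(=O)c2ccc(C)cc2)cc(OC)c(OC)c1CC(=O)OC
F3 | step 16 | racemic 2-ethyl-2-(ArO)-5,6-dimethoxy-8-(tosyloxy)naphthalene-1,3(2H,4H)-dione | CCc1c(OC2(CC)C(=O)Cc3c(OC)c(OC)cc(OS(=O)(=O)c4ccc(C)cc4)c3C2=O)c(OC)c2c(OC)c(OC)cc(OC)c2c1OC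
F4 | step 15 | 3-chloro-4-ethyl-4-(ArO)cyclobut-2-en-1-one, racemic | CCC1(Oc2c(CC)c(OC)c3c(OC)cc(OC)c(OC)c3c2OC)C(Cl)=CC1=O
F5 | step 15 | (4R)-4-ethyl-4-(ArO)-3-[(2S)-2-(methoxymethyl)pyrrolidin-1-yl]cyclobut-2-en-1-one | COC[C@@H]1CCCN1C2=CC(=O)[C@]2(CC)Oc3c(CC)c(OC)c4c(OC)cc(OC)c(OC)c4c3OC
F6 | step 19 | (S)-2-ethyl-2-[(3-ethyl-1,4,5,7,8-pentahydroxynaphthalen-2-yl)oxy]-5,6,8-trihydroxynaphthalene-1,3,4(2H)-trione | CCc1c(O[C@]2(CC)C(=O)C(=O)c3c(O)c(O)cc(O)c3C2=O)c(O)c2c(O)c(O)cc(O)c2c1O
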